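A direct plan would enlarge a six-membered ring: (S)-3-methylcyclohexanone A1 would be taken in three steps to the 2-nitro ketone A2, joined by Michael addition to methyl (E)-4-oxobut-2-enoate A3 and α-oxygenated, then enlarged in one flask by an indium double allylation with retro-Claisen cleavage to the cyclodecanone A4. Acylation at O8, reduction of the C6 ketone with lactonisation to the nitro lactone A5, base-induced loss of the nitro group and N–O cleavage would finish.
Its weakest steps would be: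
- The one-flask double allylation with ring enlargement: it must form C7–C8 and C6–C7, set C7 and C8 and cleave C1–C6 in a cascade without precedent, on a mixture of C1/C10 epimers.
- The reduction of the C6 ketone inside the ten-membered ring: reagent control between two sp3 flanks, next to the epimerisable C7, is poor, and the trans lactone depends on it.
- The three-step run-up to the simple nitro ketone A2, and the late base-induced elimination followed by zinc reduction: these expose the C8 acyloxy group and the α-methylene lactone and leave the C1=C10 geometry to ring preference.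

**Retrosynthetic overview**
- The ten-membered ring is cut at C9–C10, between the C9 carbinol and the ester-bearing alkene carbon C10, and closed last by a nickel/chromium addition of a (Z)-α-iodo enoate to an α-angeloyloxy aldehyde; this step gives the target itself.
- The γ-lactone (O, C6, C7, C11, C12) is made first: an intramolecular cyclopropanation joins C11 to C7 and C8, and strain-driven opening of the C8–C11 bond by angelate puts the ester on C8 with inversion.
- C4 and the C1–C6 chain come from (S)-citronellal (aldehyde = C6, isopropylidene end = latent C1).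
- The design has no ring enlargement, no C6 ketone, no nitro group and no step after ring closure.

Key step: step 10

Assumption: germacrane numbering is used (lactone oxygen on C6, angelate on C8, hydroxyl on C9, ester carbon C14 on C10, methyl on C4); the target is (4S,6R,7S,8S,9S,1(10)E), with C2 and C9 cis on the C1=C10 bond.

Step 1
Reactants: 1 (S)-citronellal; 2 4-methoxybenzyl propargyl ether
Product: 5 (2E,4R,6S)-1-[(4-methoxybenzyl)oxy]-6,10-dimethylundeca-2,9-dien-4-ol, via alkenylborane 3 (not isolated), via alkenylzinc 4 (not isolated)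
Conditions: 2, Cy2BH, toluene, 0 → 25 °C; Me2Zn, −78 °C; (−)-MIB [(2S)-3-exo-morpholinoisoborneol, 5 mol%, enantiomer giving 4R], then 1, −20 °C; aq. NH4Cl
Reagents that add atoms: none
Why: Catalytic asymmetric alkenylzinc addition, in which syn hydroboration of 2 fixes the E geometry of C7=C8, boron–zinc exchange gives 4, and the amino alcohol ligand directs its addition to one face of the aldehyde to set the C6 carbinol (4R in 5), while C4 comes unchanged from citronellal.

Step 2
Reactants: 5 (2E,4R,6S)-1-[(4-methoxybenzyl)oxy]-6,10-dimethylundeca-2,9-dien-4-ol; 6 (diethoxyphosphoryl)acetic acid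
Product: 7 (2E,4R,6S)-1-[(4-methoxybenzyl)oxy]-6,10-dimethylundeca-2,9-dien-4-yl (diethoxyphosphoryl)acetate
Conditions: DCC, DMAP (10 mol%), CH2Cl2, 0 → 25 °C
Reagents that add atoms: none
Why: Steglich esterification of the secondary allylic alcohol, which touches no stereocentre and brings in C11 and C12 with the phosphonate.

Step 3
Reactants: 7 (2E,4R,6S)-1-[(4-methoxybenzyl)oxy]-6,10-dimethylundeca-2,9-dien-4-yl (diethoxyphosphoryl)acetate
Product: 8 (2E,4R,6S)-1-[(4-methoxybenzyl)oxy]-6,10-dimethylundeca-2,9-dien-4-yl diazo(diethoxyphosphoryl)acetate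
Conditions: p-ABSA, DBU, MeCN, 0 → 25 °C
Reagents that add atoms: 4-acetamidobenzenesulfonyl azide CC(=O)Nc1ccc(cc1)S(=O)(=O)N=[N+]=[N-]
Why: Regitz diazo transfer to the methylene flanked by the ester and the phosphonate.

Step 4
Reactants: 8 (2E,4R,6S)-1-[(4-methoxybenzyl)oxy]-6,10-dimethylundeca-2,9-dien-4-yl diazo(diethoxyphosphoryl)acetate
Product: 9 diethyl [(1S,4R,5R,6R)-4-[(2S)-2,6-dimethylhept-5-en-1-yl]-6-{[(4-methoxybenzyl)oxy]methyl}-2-oxo-3-oxabicyclo[3.1.0]hexan-1-yl]phosphonate
Conditions: Rh2(OAc)4 (1 mol%), ClCH2CH2Cl, 80 °C, slow addition of 8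
Reagents that add atoms: none
Why: Intramolecular cyclopropanation by the rhodium carbenoid is stereospecific, so the E alkene sets C7 and C8 together with the C6 side and C9 trans on the ring, and the C5 chain should prefer the exo position because the endo transition state eclipses it with the C7–C8 bond; the minor endo isomer is removed by chromatography.

Step 5
Reactants: 9 diethyl [(1S,4R,5R,6R)-4-[(2S)-2,6-dimethylhept-5-en-1-yl]-6-{[(4-methoxybenzyl)oxy]methyl}-2-oxo-3-oxabicyclo[3.1.0]hexan-1-yl]phosphonate; 10 angelic acid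
Product: 12 (1S)-1-[(2R,3S)-2-[(2S)-2,6-dimethylhept-5-en-1-yl]-4-methylidene-5-oxooxolan-3-yl]-2-[(4-methoxybenzyl)oxy]ethyl (2Z)-2-methylbut-2-enoate, via phosphonate carbanion 11 (not isolated)
Conditions: 10, Cs2CO3 (1.1 equiv), (CH2O)n, DMSO, 50 °C
Reagents that add atoms: formaldehyde (as paraformaldehyde) C=O
Why: Homoconjugate SN2 opening of the doubly activated cyclopropane by cesium angelate at C8, whose bond to C11 is the one aligned with the lactone carbonyl, occurs with inversion and so gives the 8S angelate, and the released phosphonate carbanion is olefinated in the same flask by Horner–Wadsworth–Emmons reaction with formaldehyde.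

Step 6
Reactants: 12 (1S)-1-[(2R,3S)-2-[(2S)-2,6-dimethylhept-5-en-1-yl]-4-methylidene-5-oxooxolan-3-yl]-2-[(4-methoxybenzyl)oxy]ethyl (2Z)-2-methylbut-2-enoate
Product: 14 (1S)-2-[(4-methoxybenzyl)oxy]-1-[(2R,3S)-2-[(2S)-2-methyl-5-oxopentyl]-4-methylidene-5-oxooxolan-3-yl]ethyl (2Z)-2-methylbut-2-enoate, via diol 13 (not isolated)
Conditions: OsO4 (2 mol%), NaIO4, 2,6-lutidine, dioxane/H2O (3:1), 25 °C
Reagents that add atoms: sodium periodate (oxygen relayed by OsO4) [Na+].[O-]I(=O)(=O)=O
Why: Lemieux–Johnson cleavage, in which electrophilic OsO4 takes the electron-rich trisubstituted alkene in preference to the conjugated alkenes and periodate cleaves the diol to the C1 aldehyde.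

Step 7
Reactants: 14 (1S)-2-[(4-methoxybenzyl)oxy]-1-[(2R,3S)-2-[(2S)-2-methyl-5-oxopentyl]-4-methylidene-5-oxooxolan-3-yl]ethyl (2Z)-2-methylbut-2-enoate; 15 methyl (triphenylphosphoranylidene)acetate
Product: 17 methyl (2Z,6S)-2-iodo-7-[(2R,3S)-3-[(1S)-2-[(4-methoxybenzyl)oxy]-1-{[(2Z)-2-methylbut-2-enoyl]oxy}ethyl]-4-methylidene-5-oxooxolan-2-yl]-6-methylhept-2-enoate, via iodo ylide 16 (not isolated)
Conditions: 15, NIS, CH2Cl2, −20 °C; then K2CO3, 14, 0 → 25 °C
Reagents that add atoms: N-iodosuccinimide O=C1CCC(=O)N1I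
Why: Wittig olefination with the α-iodo ylide made in the flask, a stabilised ylide that places the ester trans to C2 and so gives the (Z)-α-iodo enoate with the ring-cis geometry needed at C1=C10.

Step 8
Reactants: 17 methyl (2Z,6S)-2-iodo-7-[(2R,3S)-3-[(1S)-2-[(4-methoxybenzyl)oxy]-1-{[(2Z)-2-methylbut-2-enoyl]oxy}ethyl]-4-methylidene-5-oxooxolan-2-yl]-6-methylhept-2-enoate
Product: 18 methyl (2Z,6S)-7-[(2R,3S)-3-[(1S)-2-hydroxy-1-{[(2Z)-2-methylbut-2-enoyl]oxy}ethyl]-4-methylidene-5-oxooxolan-2-yl]-2-iodo-6-methylhept-2-enoate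
Conditions: DDQ, CH2Cl2/pH 7 buffer (10:1), 0 °C
Reagents that add atoms: none
Why: Oxidative cleavage of the 4-methoxybenzyl ether by DDQ under buffered neutral conditions, chosen so that the angelate does not migrate from O8 to the freed primary hydroxyl.

Step 9
Reactants: 18 methyl (2Z,6S)-7-[(2R,3S)-3-[(1S)-2-hydroxy-1-{[(2Z)-2-methylbut-2-enoyl]oxy}ethyl]-4-methylidene-5-oxooxolan-2-yl]-2-iodo-6-methylhept-2-enoate
Product: 19 methyl (2Z,6S)-2-iodo-6-methyl-7-[(2R,3S)-4-methylidene-3-[(1S)-1-{[(2Z)-2-methylbut-2-enoyl]oxy}-2-oxoethyl]-5-oxooxolan-2-yl]hept-2-enoate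
Conditions: Dess–Martin periodinane, NaHCO3, CH2Cl2, 0 °C; used at once
Reagents that add atoms: none
Why: Dess–Martin oxidation under bicarbonate buffer should give the α-acyloxy aldehyde without epimerising C8.

Step 10
Reactants: 19 methyl (2Z,6S)-2-iodo-6-methyl-7-[(2R,3S)-4-methylidene-3-[(1S)-1-{[(2Z)-2-methylbut-2-enoyl]oxy}-2-oxoethyl]-5-oxooxolan-2-yl]hept-2-enoate
Product: 21 CNP0552150.1 (target), via alkenylchromium 20 (not isolated)
Conditions: CrCl2 (10 equiv), NiCl2 (2 mol%), degassed DMSO/THF (3:1), 25 °C, 19 added by syringe pump (final 2 mM); aq. work-up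
Reagents that add atoms: none
Why: Zerovalent nickel, formed from NiCl2 by CrCl2, inserts into the C10–I bond and hands the alkenyl group to trivalent chromium, and the alkenylchromium 20 adds to the C9 aldehyde (Nozaki–Hiyama–Kishi reaction). The closest known reactions are closures of medium carbocycles from vinyl iodide aldehydes under these conditions and couplings of 2-iodo enoates with aldehydes to Baylis–Hillman-type carbinols. The ten-membered ring closes by a 10-exo-trig addition at C9, and the C1=C10 geometry is carried in from the Z iodide and is the ring-cis one. C9 is the one new stereocentre: with the C8–O bond anti to the forming C9–C10 bond (polar Felkin–Anh), the tether holds C7 gauche to C10 and the chromium-bound oxygen must point out of the forming ring, anti to C7, which leads to the 8,9-threo (9S) carbinol. The step needs chemoselectivity for the aldehyde over the esters, the lactone and the methylene acceptor, which the organochromium reagent has, and cyclisation over oligomerisation, which slow addition at high dilution should secure.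

**Compound list**
1 | (S)-citronellal, (3S)-3,7-dimethyloct-6-enal | O=CC[C@@H](C)CCC=C(C)C | starting material
2 | 4-methoxybenzyl propargyl ether, 1-methoxy-4-[(prop-2-yn-1-yloxy)methyl]benzene | C#CCOCc1ccc(OC)cc1 | starting material
3 | dicyclohexyl[(1E)-3-[(4-methoxybenzyl)oxy]prop-1-en-1-yl]borane | COc1ccc(COC/C=C/B(C2CCCCC2)C2CCCCC2)cc1 | intermediate
4 | [(1E)-3-[(4-methoxybenzyl)oxy]prop-1-en-1-yl](methyl)zinc | COc1ccc(COC/C=C/[Zn]C)cc1 | intermediate
5 | (2E,4R,6S)-1-[(4-methoxybenzyl)oxy]-6,10-dimethylundeca-2,9-dien-4-ol | CC(C)=CCC[C@H](C)C[C@@H](O)/C=C/COCc1ccc(OC)cc1 | intermediate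
6 | (diethoxyphosphoryl)acetic acid | OC(=O)CP(=O)(OCC)OCC | starting material
7 | (2E,4R,6S)-1-[(4-methoxybenzyl)oxy]-6,10-dimethylundeca-2,9-dien-4-yl (diethoxyphosphoryl)acetate | CC(C)=CCC[C@H](C)C[C@@H](OC(=O)CP(=O)(OCC)OCC)/C=C/COCc1ccc(OC)cc1 | intermediate
8 | (2E,4R,6S)-1-[(4-methoxybenzyl)oxy]-6,10-dimethylundeca-2,9-dien-4-yl diazo(diethoxyphosphoryl)acetate | CC(C)=CCC[C@H](C)C[C@@H](OC(=O)C(=[N+]=[N-])P(=O)(OCC)OCC)/C=C/COCc1ccc(OC)cc1 | intermediate
9 | diethyl [(1S,4R,5R,6R)-4-[(2S)-2,6-dimethylhept-5-en-1-yl]-6-{[(4-methoxybenzyl)oxy]methyl}-2-oxo-3-oxabicyclo[3.1.0]hexan-1-yl]phosphonate (cyclopropane C7–C8–C11; C5 chain exo) | CC(C)=CCC[C@H](C)C[C@H]1OC(=O)[C@]2(P(=O)(OCC)OCC)[C@@H](COCc3ccc(OC)cc3)[C@H]12 | intermediate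
10 | angelic acid, (2Z)-2-methylbut-2-enoic acid | C/C=C(/C)C(=O)O | starting material
11 | cesium salt of the ring-opened α-phosphono lactone carbanion with the C8 angelate (drawn as the carbanion) | CC(C)=CCC[C@H](C)C[C@H]1OC(=O)[C-](P(=O)(OCC)OCC)[C@@H]1[C@@H](COCc2ccc(OC)cc2)OC(=O)/C(C)=C\C.[Cs+] | intermediate
12 | (1S)-1-[(2R,3S)-2-[(2S)-2,6-dimethylhept-5-en-1-yl]-4-methylidene-5-oxooxolan-3-yl]-2-[(4-methoxybenzyl)oxy]ethyl (2Z)-2-methylbut-2-enoate | CC(C)=CCC[C@H](C)C[C@H]1OC(=O)C(=C)[C@@H]1[C@@H](COCc2ccc(OC)cc2)OC(=O)/C(C)=C\C | intermediate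
13 | (1S)-1-[(2R,3S)-2-[(2S)-5,6-dihydroxy-2,6-dimethylheptyl]-4-methylidene-5-oxooxolan-3-yl]-2-[(4-methoxybenzyl)oxy]ethyl (2Z)-2-methylbut-2-enoate (both epimers at the new carbinol) | CC(C)(O)C(O)CC[C@H](C)C[C@H]1OC(=O)C(=C)[C@@H]1[C@@H](COCc2ccc(OC)cc2)OC(=O)/C(C)=C\C | intermediate
14 | (1S)-2-[(4-methoxybenzyl)oxy]-1-[(2R,3S)-2-[(2S)-2-methyl-5-oxopentyl]-4-methylidene-5-oxooxolan-3-yl]ethyl (2Z)-2-methylbut-2-enoate | O=CCC[C@H](C)C[C@H]1OC(=O)C(=C)[C@@H]1[C@@H](COCc2ccc(OC)cc2)OC(=O)/C(C)=C\C | intermediate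
15 | methyl (triphenylphosphoranylidene)acetate | COC(=O)C=P(c1ccccc1)(c1ccccc1)c1ccccc1 | starting material
16 | methyl iodo(triphenylphosphoranylidene)acetate | COC(=O)C(I)=P(c1ccccc1)(c1ccccc1)c1ccccc1 | intermediate
17 | methyl (2Z,6S)-2-iodo-7-[(2R,3S)-3-[(1S)-2-[(4-methoxybenzyl)oxy]-1-{[(2Z)-2-methylbut-2-enoyl]oxy}ethyl]-4-methylidene-5-oxooxolan-2-yl]-6-methylhept-2-enoate | COC(=O)/C(I)=C/CC[C@H](C)C[C@H]1OC(=O)C(=C)[C@@H]1[C@@H](COCc2ccc(OC)cc2)OC(=O)/C(C)=C\C | intermediate
18 | methyl (2Z,6S)-7-[(2R,3S)-3-[(1S)-2-hydroxy-1-{[(2Z)-2-methylbut-2-enoyl]oxy}ethyl]-4-methylidene-5-oxooxolan-2-yl]-2-iodo-6-methylhept-2-enoate | COC(=O)/C(I)=C/CC[C@H](C)C[C@H]1OC(=O)C(=C)[C@@H]1[C@@H](CO)OC(=O)/C(C)=C\C | intermediate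
19 | methyl (2Z,6S)-2-iodo-6-methyl-7-[(2R,3S)-4-methylidene-3-[(1S)-1-{[(2Z)-2-methylbut-2-enoyl]oxy}-2-oxoethyl]-5-oxooxolan-2-yl]hept-2-enoate | COC(=O)/C(I)=C/CC[C@H](C)C[C@H]1OC(=O)C(=C)[C@@H]1[C@@H](C=O)OC(=O)/C(C)=C\C | intermediate
20 | alkenylchromium dichloride from 19 (C10–Cr in place of C10–I; solvent ligands omitted) | COC(=O)/C([Cr](Cl)Cl)=C/CC[C@H](C)C[C@H]1OC(=O)C(=C)[C@@H]1[C@@H](C=O)OC(=O)/C(C)=C\C | intermediate
21 | CNP0552150.1, methyl (3aS,4S,5S,6E,10S,11aR)-5-hydroxy-10-methyl-3-methylidene-4-{[(2Z)-2-methylbut-2-enoyl]oxy}-2-oxo-2,3,3a,4,5,8,9,10,11,11a-decahydrocyclodeca[b]furan-6-carboxylate; germacrane numbering (4S,6R,7S,8S,9S,1(10)E) | C=C1C(=O)O[C@@H]2C[C@@H](C)CC/C=C(/C(=O)OC)[C@H](O)[C@@H](OC(=O)/C(C)=C\C)[C@@H]12 | target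

Total step count: 10. Longest linear sequence: 10 steps (from 1).

**Steps most likely to fail**

Risk 1, step 10: the ring-closing addition may show poor facial selectivity at the C9 aldehyde and give the 9R carbinol, beside intermolecular coupling. Fallback, from 19 back to 21: the ring is closed under the same conditions without regard to C9, so that C9 is set by ketone reduction instead of by the C–C bond formation. The mixture of 21 and its C9 epimer F1 is oxidised with Dess–Martin periodinane to the cross-conjugated 9-ketone F2. F2 is reduced by Corey–Bakshi–Shibata reduction (2-methyl-CBS-oxazaborolidine, catecholborane, toluene, −60 °C; alkenyl flank as the large group, enantiomer chosen for 9S) to 21.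

Risk 2, step 5: the weakly nucleophilic carboxylate may attack the β-alkoxy-substituted C8 too slowly, and base may expel the C8 acyloxy group from the product through γ-deprotonation of the methylene lactone. A low exo/endo ratio in step 4 would hurt the same stage. Fallback, from 5 back to 12, which takes the C8 oxygen from an epoxide and forms C7–C11 by a radical cyclisation: Sharpless epoxidation of 5 (Ti(OiPr)4, D-(−)-diisopropyl tartrate, t-BuOOH, 4 Å MS, CH2Cl2, −20 °C; matched pair) should give the erythro epoxy alcohol F3. O-Propargylation (NaH, propargyl bromide, Bu4NI cat., THF, 0 °C) would give the propargyl ether F4. Cp2TiCl (trivalent titanium, made from Cp2TiCl2 and Zn in THF) would open the epoxide to the C7 radical, which closes 5-exo-dig trans to the C5 chain and gives the methylenetetrahydrofuran alcohol F5, whose C8 hydroxyl comes from the epoxide with retention. Esterification with 10 through its mixed anhydride (2,4,6-trichlorobenzoyl chloride, Et3N, toluene, 80 °C) would give the angelate F6, and allylic oxidation of the ring CH2 next to oxygen with CrO3·(pyridine)2 in CH2Cl2 would return to 12.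

Risk 3, step 1: the ligand-controlled addition to an enolisable, α-unbranched aldehyde may show too little facial selectivity and leave the C6 epimer. Fallback, from 1 and 2 (through 4) back to 5: the alkenylzinc 4 is added to 1 without the ligand to give 5 together with its carbinol epimer F7. The mixture is oxidised with MnO2 to the enone F8, which is reduced by Corey–Bakshi–Shibata reduction (2-methyl-CBS-oxazaborolidine, BH3·SMe2, THF, −30 °C; enantiomer chosen for 4R) to 5.

**Further compounds**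
F1 | step 10 | C9 epimer (9R) of 21 | C=C1C(=O)O[C@@H]2C[C@@H](C)CC/C=C(/C(=O)OC)[C@@H](O)[C@@H](OC(=O)/C(C)=C\C)[C@@H]12
F2 | step 10 | 9-ketone of 21 (cross-conjugated enone, C8 angelate kept) | C=C1C(=O)O[C@@H]2C[C@@H](C)CC/C=C(/C(=O)OC)C(=O)[C@@H](OC(=O)/C(C)=C\C)[C@@H]12
F3 | step 5 | (1R,3S)-1-[(2R,3R)-3-{[(4-methoxybenzyl)oxy]methyl}oxiran-2-yl]-3,7-dimethyloct-6-en-1-ol | CC(C)=CCC[C@H](C)C[C@@H](O)[C@H]1O[C@@H]1COCc2ccc(OC)cc2
F4 | step 5 | O-propargyl ether of F3 | CC(C)=CCC[C@H](C)C[C@@H](OCC#C)[C@H]1O[C@@H]1COCc2ccc(OC)cc2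
F5 | step 5 | (1S)-1-[(2R,3R)-2-[(2S)-2,6-dimethylhept-5-en-1-yl]-4-methylideneoxolan-3-yl]-2-[(4-methoxybenzyl)oxy]ethan-1-ol | CC(C)=CCC[C@H](C)C[C@H]1OCC(=C)[C@@H]1[C@H](O)COCc2ccc(OC)cc2
F6 | step 5 | (2Z)-2-methylbut-2-enoate (angelate) of F5 | CC(C)=CCC[C@H](C)C[C@H]1OCC(=C)[C@@H]1[C@@H](COCc2ccc(OC)cc2)OC(=O)/C(C)=C\C
F7 | step 1 | (2E,4S,6S)-1-[(4-methoxybenzyl)oxy]-6,10-dimethylundeca-2,9-dien-4-ol (carbinol epimer of 5) | CC(C)=CCC[C@H](C)C[C@H](O)/C=C/COCc1ccc(OC)cc1
F8 | step 1 | (2E,6S)-1-[(4-methoxybenzyl)oxy]-6,10-dimethylundeca-2,9-dien-4-one | CC(C)=CCC[C@H](C)CC(=O)/C=C/COCc1ccc(OC)cc1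
A1 | direct plan | (S)-3-methylcyclohexanone | O=C1C[C@@H](C)CCC1
A2 | direct plan | (5S)-5-methyl-2-nitrocyclohexan-1-one | O=C1C[C@@H](C)CCC1[N+](=O)[O-]
A3 | direct plan | methyl (E)-4-oxobut-2-enoate | COC(=O)/C=C/C=O
A4 | direct plan | ten-membered nitro keto ester (C6 ketone, C7 methyl acrylate unit, C8 hydroxyl, C9 tetramethylpiperidinyloxy ether, C10 methyl ester, C1 nitro group) | O=C1C[C@@H](C)CCC([N+](=O)[O-])C(C(=O)OC)[C@H](ON2C(C)(C)CCCC2(C)C)[C@@H](O)[C@H]1C(=C)C(=O)OC
A5 | direct plan | C1-nitro α-methylene lactone with C8 angelate and C9 tetramethylpiperidinyloxy ether | O=C1O[C@@H]2C[C@@H](C)CCC([N+](=O)[O-])C(C(=O)OC)[C@H](ON3C(C)(C)CCCC3(C)C)[C@@H](OC(=O)/C(C)=C\C)[C@H]2C1=C
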